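**Retrosynthetic overview**

1. The target comes from NaBH4 reduction of the closed 3-formyl dihydropyran (elenolate-type monoaldehyde).
2. That dihydropyran, the only ring of the target, is closed by intramolecular oxa-Michael addition of a formyl-ester enol oxygen to an (E)-ethylidene enal, the same closure by which the oleuropein aglycone forms after deglycosylation; it sets C2 and C3 from C4.
3. The open enol–enal is released in the flask: hydroxytyrosol opens an enol δ-lactone (acyl transfer forms the ester and frees the enol), then acid unmasks the enal.
4. The enol lactone comes from an oxidative carbene-catalysed annulation of methyl formylacetate with a dienal acetal; this sets the one catalyst-controlled stereocentre.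
5. The dienal acetal comes from crotonaldehyde. Ring order: transient enol lactone (step 4, opened in step 5), then the dihydropyran (step 5).

Assumption: the sodium enolate of methyl formylacetate (9) is bought (otherwise one Claisen condensation of methyl acetate with methyl formate and NaOMe), and both antipodes of the triazolium precatalyst are commercial.

**Route**

Step 1
Reactants: 1 crotonaldehyde, (E)-but-2-enal
Product: 3 (Z)-2-bromobut-2-enal, via 2,3-dibromobutanal 2 (not isolated)
Conditions: Br2 (1.0 equiv), CH2Cl2, 0 °C; then Et3N (1.2 equiv), 0 °C to rt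
Reagents that add atoms: bromine, BrBr
Why: Alkene bromination followed by E1cB dehydrobromination (α-proton, β-bromide) gives the α-bromoenal, and the reversible enolate pathway delivers the more stable Z isomer (methyl trans to CHO), which later becomes the (E)-ethylidene geometry that the ring closure needs.

Step 2
Reactants: 3 (Z)-2-bromobut-2-enal
Product: 4 (Z)-2-bromo-1,1-dimethoxybut-2-ene
Conditions: HC(OMe)3 (1.5 equiv), MeOH, p-TsOH·H2O (2 mol%), rt; NaHCO3 quench, distil
Reagents that add atoms: trimethyl orthoformate, COC(OC)OC; methanol, CO
Why: Acid-catalysed acetalisation with the orthoformate as water scavenger masks the aldehyde so that the vinyl bromide can be lithiated and only one enal is present in the carbene step, and it leaves the alkene geometry untouched.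

Step 3
Reactants: 4 (Z)-2-bromo-1,1-dimethoxybut-2-ene; 5 (E)-3-(dimethylamino)prop-2-enal
Product: 8 (2E,4E)-4-(dimethoxymethyl)hexa-2,4-dienal, via vinyllithium 6 (not isolated), via lithium alkoxide adduct 7 (not isolated)
Conditions: t-BuLi (2.1 equiv), THF, −78 °C; 5 (1.1 equiv), −78 to −20 °C; then aq. AcOH/NaOAc buffer (pH about 4.5), 0 °C
Reagents that add atoms: water, O
Why: Bromine–lithium exchange proceeds with retention of alkene geometry (an α-acrolein-anion equivalent), the vinyllithium adds 1,2 to the vinylogous formamide, and mild acid expels dimethylamine from the amino-allyl alcohol (vinylogous formylation) to give the (E)-enal, while the acetal, deactivated by the electron-poor dienal, survives the buffered work-up.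

Step 4
Reactants: 8 (2E,4E)-4-(dimethoxymethyl)hexa-2,4-dienal; 9 sodium (E)-3-methoxy-3-oxoprop-1-en-1-olate (1.3 equiv)
Product: 11 methyl (4S)-4-[(2E)-1,1-dimethoxybut-2-en-2-yl]-2-oxo-3,4-dihydro-2H-pyran-5-carboxylate, via methyl formylacetate 10 (not isolated)
Conditions: AcOH (1.2 equiv), aminoindanol-derived N-mesityl triazolium chloride (10 mol%, the antipode that gives 4S), 3,3',5,5'-tetra-tert-butyldiphenoquinone (1.2 equiv), 4 Å molecular sieves, THF, rt
Reagents that add atoms: none
Why: Proposed new method: the carbene and the quinone oxidant turn the enal carbonyl into a catalyst-bound α,β-unsaturated acyl donor at the carboxyl oxidation level, the enol of formylacetate adds to its β-carbon (by O-addition and [3,3] shift or by direct Michael addition, which favours β- over δ-attack) and O-acylation by the resulting enol closes the lactone and frees the catalyst, the aminoindanol backbone shielding one face so that C4 is set as S; the closest known reaction type is the oxidative NHC-catalysed annulation of enals with β-keto esters and 1,3-diketones to 3,4-dihydropyran-2-ones, extended here to a β-formyl ester.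

Step 5
Reactants: 11 methyl (4S)-4-[(2E)-1,1-dimethoxybut-2-en-2-yl]-2-oxo-3,4-dihydro-2H-pyran-5-carboxylate; 12 hydroxytyrosol, 2-(3,4-dihydroxyphenyl)ethanol (1.3 equiv)
Product: 16 methyl (2S,3R,4S)-4-{2-[2-(3,4-dihydroxyphenyl)ethoxy]-2-oxoethyl}-3-(hydroxymethyl)-2-methyl-3,4-dihydro-2H-pyran-5-carboxylate, via ring-opened enol ester acetal 13 (not isolated), via open enol enal 14 (not isolated), via closed monoaldehyde 15 (not isolated)
Conditions: Et3N (1.2 equiv), DMAP (10 mol%), MeCN, 0 °C to rt; then 1 M aq. HCl (2.5 equiv), THF, rt, about 2 h; then NaHCO3 to pH 6–7, NaBH4 (1.5 equiv), 0 °C, 15 min, AcOH quench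
Reagents that add atoms: water, O
Why: DMAP-catalysed acyl transfer from the enol lactone (an active enol ester) to the primary alcohol of hydroxytyrosol gives the ester and frees the formyl-ester enol (phenol acylation is reversible and drains to the alkyl ester), acetal hydrolysis then unveils the (E)-ethylidene enal and the enol oxygen adds to it in a six-membered intramolecular oxa-Michael reaction as in the closure of the oleuropein aglycone: with the C4–H eclipsing the enal double bond to avoid allylic 1,3-strain with the cis methyl group the oxygen attacks the face that gives 2S, protonation of the resulting enol places the formyl group trans to the C4 side chain (the epimerisable, thermodynamic position), and immediate NaBH4 reduction of the aldehyde, to which the esters and the vinylogous carbonate are inert, fixes C2 and C3 before retro-oxa-Michael equilibration.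

**Compound list**

1 | (E)-but-2-enal (crotonaldehyde) | C/C=C/C=O | starting material
2 | (2RS,3SR)-2,3-dibromobutanal (racemic anti adduct) | C[C@H](Br)[C@H](Br)C=O | intermediate
3 | (Z)-2-bromobut-2-enal | C/C=C(\Br)C=O | intermediate
4 | (Z)-2-bromo-1,1-dimethoxybut-2-ene | C/C=C(\Br)C(OC)OC | intermediate
5 | (E)-3-(dimethylamino)prop-2-enal | CN(C)/C=C/C=O | starting material
6 | [(E)-1,1-dimethoxybut-2-en-2-yl]lithium | C/C=C(\[Li])C(OC)OC | intermediate
7 | lithium (1E,4E)-4-(dimethoxymethyl)-1-(dimethylamino)hexa-1,4-dien-3-olate (racemic at C3) | C/C=C(\C(O[Li])/C=C/N(C)C)C(OC)OC | intermediate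
8 | (2E,4E)-4-(dimethoxymethyl)hexa-2,4-dienal | C/C=C(\C=C\C=O)C(OC)OC | intermediate
9 | sodium (E)-3-methoxy-3-oxoprop-1-en-1-olate (sodium enolate of methyl formylacetate) | [Na+].[O-]/C=C/C(=O)OC | starting material
10 | methyl 3-oxopropanoate (methyl formylacetate, reacts as its enol) | COC(=O)CC=O | intermediate
11 | methyl (4S)-4-[(2E)-1,1-dimethoxybut-2-en-2-yl]-2-oxo-3,4-dihydro-2H-pyran-5-carboxylate | C/C=C(/C(OC)OC)[C@@H]1CC(=O)OC=C1C(=O)OC | intermediate
12 | hydroxytyrosol, 2-(3,4-dihydroxyphenyl)ethanol | OCCc1ccc(O)c(O)c1 | starting material
13 | 1-[2-(3,4-dihydroxyphenyl)ethyl] 5-methyl (3S,4Z)-3-[(2E)-1,1-dimethoxybut-2-en-2-yl]-4-(hydroxymethylidene)pentanedioate | C/C=C(/C(OC)OC)[C@H](CC(=O)OCCc1ccc(O)c(O)c1)/C(C(=O)OC)=C/O | intermediate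
14 | 1-[2-(3,4-dihydroxyphenyl)ethyl] 5-methyl (3S,4Z)-4-(hydroxymethylidene)-3-[(2E)-1-oxobut-2-en-2-yl]pentanedioate (open enol form of the oleuropein aglycone) | C/C=C(/C=O)[C@H](CC(=O)OCCc1ccc(O)c(O)c1)/C(C(=O)OC)=C/O | intermediate
15 | methyl (2S,3S,4S)-4-{2-[2-(3,4-dihydroxyphenyl)ethoxy]-2-oxoethyl}-3-formyl-2-methyl-3,4-dihydro-2H-pyran-5-carboxylate | COC(=O)C1=CO[C@@H](C)[C@@H](C=O)[C@@H]1CC(=O)OCCc1ccc(O)c(O)c1 | intermediate
16 | methyl (2S,3R,4S)-4-{2-[2-(3,4-dihydroxyphenyl)ethoxy]-2-oxoethyl}-3-(hydroxymethyl)-2-methyl-3,4-dihydro-2H-pyran-5-carboxylate | COC(=O)C1=CO[C@@H](C)[C@@H](CO)[C@@H]1CC(=O)OCCc1ccc(O)c(O)c1 | target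

**Step count and risks**

Total step count: 5. Longest linear sequence: 5 steps (1 to 16).

The three steps most likely to fail:

Step 4. The aldehyde tautomer of the formyl ester may itself be taken up by the carbene, δ-addition may compete, and the enantioselectivity with an alkenyl β-substituent is untested. The fallback sets out from 8 and replaces carbene and oxidant activation by acyl ammonium catalysis. Pinnick oxidation (NaClO2, NaH2PO4/Na2HPO4 buffer at pH about 5, 2-methylbut-2-ene, t-BuOH/H2O) gives (2E,4E)-4-(dimethoxymethyl)hexa-2,4-dienoic acid F1. Pivaloyl chloride and i-Pr2NEt convert it into (2E,4E)-4-(dimethoxymethyl)hexa-2,4-dienoic pivalic anhydride F2. A chiral isothiourea (HyperBTM, the antipode that gives 4S) then forms the α,β-unsaturated acyl ammonium from F2, and this undergoes Michael addition and lactonisation with 10 (freed from 9). The fallback comes back to the route at 11.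

Step 5. The acyl transfer may stall through re-closure of the lactone or stray onto the catechol, some C2 epimer may form, and the product alcohol can lactonise onto the side-chain ester if the reduction is left basic. The fallback sets out from 11 and puts ring closure before esterification. LiOH (1.05 equiv, THF/H2O, 0 °C) opens the enol lactone; acidification to pH 2 hydrolyses the acetal and the same oxa-Michael closure on the free acid gives (2S,3S,4S)-elenolic acid F3, which is purified from any C2 epimer. Mitsunobu esterification of F3 with 12 (PPh3, DIAD, THF, 0 °C), which is selective for the primary alcohol over the phenols, gives the monoaldehyde. The fallback comes back to the route at 15, which is then reduced with NaBH4 as in step 5.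

Step 3. The vinyllithium may decompose, or the acetal may be lost in the hydrolytic work-up. The fallback sets out from 4 and avoids organolithium chemistry: a Mizoroki–Heck coupling with acrolein (Pd(OAc)2 5 mol%, Bu4NCl, NaHCO3, DMF, 50 °C) proceeds with retention of the bromoalkene geometry. It makes no compound outside the list (none F0) and comes back to the route at 8.

**Further compounds**

F0 | step 3 | none | none
F1 | step 4 | (2E,4E)-4-(dimethoxymethyl)hexa-2,4-dienoic acid | C/C=C(\C=C\C(=O)O)C(OC)OC
F2 | step 4 | (2E,4E)-4-(dimethoxymethyl)hexa-2,4-dienoic pivalic anhydride | C/C=C(\C=C\C(=O)OC(=O)C(C)(C)C)C(OC)OC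
F3 | step 5 | (2S,3S,4S)-elenolic acid, 2-[(2S,3S,4S)-3-formyl-5-(methoxycarbonyl)-2-methyl-3,4-dihydro-2H-pyran-4-yl]acetic acid | COC(=O)C1=CO[C@@H](C)[C@@H](C=O)[C@@H]1CC(=O)O
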